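Numbering: C1 is the benzylic CH2, C16 the carbinol CH and C17 the CH3. The target is 5-[(16S)-16-hydroxyheptadecyl]benzene-1,3-diol.
Cuts: first C5–C6 in the middle of the chain (sp3–sp3), then C14–C15 in the C6–C17 half and the ring carbon–C1 bond in the aryl half. The three OH groups travel as benzyl ethers.
Enabling feature: C5 and C6 are plain, unbranched CH2 groups of the bare (CH2)15 tether, five carbons from the benzene ring and ten from C16. C6 can therefore be the end carbon of a 1-alkene and C5 a primary bromide, and no neighbouring group can eliminate, chelate or epimerise.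
Forward: the C3 epoxide and a C9 Grignard reagent give the C12 alkenol, and an aryl Grignard reagent and a C5 dibromide give the bromopentyl arene. Hydroboration then puts boron on C6 and palladium joins C6 to C5 at the saturated oxidation level. No ring is built, since the benzene ring is bought.
Stereochemistry: C16 is the stereocenter of (S)-propylene oxide, and its C–O bond is never broken.
One hydrogenolysis at the end frees all three hydroxyl groups.

Key step: step 4

Remark: 1, 2, 6 and 7 are taken as catalogue compounds, and 9-BBN (a dimer in the bottle) is written as its monomer.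

Step 1
Reactants: 1 9-bromonon-1-ene; 2 (S)-propylene oxide
Product: 4 (2S)-dodec-11-en-2-ol, via non-8-enylmagnesium bromide 3 (not isolated)
Conditions: Mg, THF, rt to 40 °C; then CuI (10 mol %), 2, THF, −30 to 0 °C; aq NH4Cl
Reagents that add atoms: magnesium, [Mg] (held in 3 only; none of it stays in 4)
Why: This is a copper-catalysed Grignard opening of a terminal epoxide by SN2 attack at the unsubstituted CH2, so no new stereocenter forms and the untouched C–O carbon of 2 becomes C16 with its (S) configuration unchanged.

Step 2
Reactants: 4 (2S)-dodec-11-en-2-ol
Product: 5 benzyl (2S)-dodec-11-en-2-yl ether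
Conditions: NaH, BnBr, Bu4NI (cat.), THF, 0 °C to rt
Reagents that add atoms: benzyl bromide, BrCc1ccccc1
Why: This Williamson ether synthesis alkylates oxygen without touching the C16–O bond, keeps the hydroxyl group from consuming 9-BBN, and installs a group that leaves together with the aryl benzyl ethers.

Step 3
Reactants: 6 1,3-bis(benzyloxy)-5-bromobenzene; 7 1,5-dibromopentane
Product: 9 1,3-bis(benzyloxy)-5-(5-bromopentyl)benzene, via 3,5-bis(benzyloxy)phenylmagnesium bromide 8 (not isolated)
Conditions: Mg, I2 (cat.), THF, reflux; then slow addition to 7 (4 equiv), Li2CuCl4 (3 mol %), THF, 0 °C to rt; excess 7 distilled off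
Reagents that add atoms: magnesium, [Mg] (held in 8 only; none of it stays in 9)
Why: This is a copper-catalysed cross-coupling of an aryl Grignard reagent with a primary alkyl bromide, in which inverse addition to an excess of the symmetrical dibromide should hold the reaction at monosubstitution while the benzyl ethers stay inert.

Step 4
Reactants: 5 benzyl (2S)-dodec-11-en-2-yl ether; 9 1,3-bis(benzyloxy)-5-(5-bromopentyl)benzene
Product: 11 1,3-bis(benzyloxy)-5-[(16S)-16-(benzyloxy)heptadecyl]benzene, via B-alkyl-9-BBN 10 (not isolated)
Conditions: 5 (1.2 equiv), 9-BBN (0.5 M in THF), rt; then 9, Pd(OAc)2 (4 mol %), PCy3 (8 mol %), K3PO4·H2O, THF, rt; filtration through silica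
Reagents that add atoms: 9-borabicyclo[3.3.1]nonane (9-BBN), B1C2CCCC1CCC2 (held in 10 only; the boron unit leaves again before 11)
Why: 9-BBN adds its B–H bond across the C6=C7 double bond of 5 through a four-centre transition state, and the bulk of the bicyclic borane places boron on the terminal carbon C6 to give 10. Pd(0)/PCy3 then inserts into the primary C5–Br bond of 9 in an SN2-like oxidative addition, the borane activated by phosphate and water hands its primary alkyl group to palladium, and reductive elimination forms the C5–C6 σ-bond directly at the saturated oxidation level of the target. The closest known reaction type is the room-temperature alkyl–alkyl Suzuki–Miyaura cross-coupling of B-alkyl-9-BBN reagents with unactivated primary alkyl bromides that carry β-hydrogens. No ring is closed and no stereocenter is formed; C16 lies ten carbons from the reacting end and its C–O bond takes no part, so the (S) configuration is carried through. The step needs terminal regioselectivity in the hydroboration (secured by the unbranched monosubstituted alkene and by 9-BBN), transfer of the primary alkyl group rather than the secondary carbons of the borabicycle (secured by the faster transfer of primary B–C bonds), and coupling ahead of β-hydride elimination (secured by the bulky, electron-rich PCy3 and the unhindered CH2 termini). Chemoselectivity is given because 9 holds only one carbon–halogen bond and the aryl and alkyl benzyl ethers are inert to borane, phosphate and Pd(0).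

Step 5
Reactants: 11 1,3-bis(benzyloxy)-5-[(16S)-16-(benzyloxy)heptadecyl]benzene
Product: 12 hansfordiol A, 5-[(16S)-16-hydroxyheptadecyl]benzene-1,3-diol
Conditions: H2 (1 atm), 10% Pd/C, EtOAc–EtOH, rt
Reagents that add atoms: none
Why: Catalytic hydrogenolysis of benzyl ethers cleaves only the three PhCH2–O bonds, so the C16–O bond and its (S) configuration remain and the resorcinol ring should not be reduced under these mild conditions.

Compound list
1 | 9-bromonon-1-ene | C=CCCCCCCCBr | starting material
2 | (S)-propylene oxide, (2S)-2-methyloxirane | C[C@H]1CO1 | starting material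
3 | non-8-enylmagnesium bromide | C=CCCCCCCC[Mg]Br | intermediate
4 | (2S)-dodec-11-en-2-ol | C[C@H](O)CCCCCCCCC=C | intermediate
5 | benzyl (2S)-dodec-11-en-2-yl ether | C[C@H](OCc1ccccc1)CCCCCCCCC=C | intermediate
6 | 1,3-bis(benzyloxy)-5-bromobenzene | Brc1cc(OCc2ccccc2)cc(OCc2ccccc2)c1 | starting material
7 | 1,5-dibromopentane | BrCCCCCBr | starting material
8 | 3,5-bis(benzyloxy)phenylmagnesium bromide | Br[Mg]c1cc(OCc2ccccc2)cc(OCc2ccccc2)c1 | intermediate
9 | 1,3-bis(benzyloxy)-5-(5-bromopentyl)benzene | BrCCCCCc1cc(OCc2ccccc2)cc(OCc2ccccc2)c1 | intermediate
10 | 9-[(11S)-11-(benzyloxy)dodecyl]-9-borabicyclo[3.3.1]nonane | C[C@H](OCc1ccccc1)CCCCCCCCCCB1C2CCCC1CCC2 | intermediate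
11 | 1,3-bis(benzyloxy)-5-[(16S)-16-(benzyloxy)heptadecyl]benzene | C[C@H](OCc1ccccc1)CCCCCCCCCCCCCCCc1cc(OCc2ccccc2)cc(OCc2ccccc2)c1 | intermediate
12 | hansfordiol A, 5-[(16S)-16-hydroxyheptadecyl]benzene-1,3-diol | C[C@H](O)CCCCCCCCCCCCCCCc1cc(O)cc(O)c1 | target

Total steps: 5. Longest linear sequence: 4 (steps 1, 2, 4, 5).

Steps most likely to fail

1. Step 4.
- Risk: β-hydride elimination or hydrodebromination of the alkylpalladium species may outrun a slow transmetalation, and air may oxidise PCy3 or the borane.
- Fallback, setting out from 5 and 9 and coming back at 11: the polarity at the junction is reversed and copper replaces palladium. Borane 10, made as in step 4, would be oxidised with NaOH/H2O2 to (11S)-11-(benzyloxy)dodecan-1-ol F1. TsCl/pyridine should convert this into (11S)-11-(benzyloxy)dodecyl 4-methylbenzenesulfonate F2. Bromide 9 would be turned with Mg in THF into 5-[3,5-bis(benzyloxy)phenyl]pentylmagnesium bromide F3. This Grignard reagent should displace the tosylate under Li2CuCl4 catalysis (THF, −78 °C to rt) and form the same C5–C6 bond of 11.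

2. Step 3.
- Risk: a second substitution may occur at the remaining C–Br end, the aryl Grignard reagent may homocouple, or magnesium may insert sluggishly into the aryl bromide.
- Fallback, setting out from 6 and coming back at 9: the aryl carbon becomes the electrophile, so no symmetrical dielectrophile is needed. Commercial 5-bromopent-1-ene would be hydroborated with 9-BBN to 9-(5-bromopentyl)-9-borabicyclo[3.3.1]nonane F4. This would be coupled with 6 in an sp2–sp3 B-alkyl Suzuki–Miyaura reaction (PdCl2(dppf), K3PO4, THF–H2O, 50 °C). The dppf-ligated palladium should insert into the aryl C–Br bond only and leave the primary alkyl bromide of 9 in place.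

3. Step 1.
- Risk: bromide may open the epoxide in competition (halohydrin formation), magnesium salts may rearrange the epoxide before addition, and Wurtz dimerisation may occur while the Grignard reagent forms.
- Fallback, setting out from 1 and coming back at 4: the stereocenter is set by an enzyme instead of the chiral pool. Ethyl acetoacetate would be alkylated with 1 (NaOEt, EtOH, reflux) to racemic ethyl 2-acetylundec-10-enoate F5. Saponification and acidification would give 2-acetylundec-10-enoic acid F6, which should lose CO2 on warming to give dodec-11-en-2-one F7. An (S)-selective (Prelog-type) NAD(P)H-dependent alcohol dehydrogenase (ketoreductase class), run with 2-propanol as hydride source, should tell the methyl group from the long alkyl group and reduce the ketone to 4.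

Further compounds
F1 | step 4 | (11S)-11-(benzyloxy)dodecan-1-ol | C[C@H](OCc1ccccc1)CCCCCCCCCCO
F2 | step 4 | (11S)-11-(benzyloxy)dodecyl 4-methylbenzenesulfonate | C[C@H](OCc1ccccc1)CCCCCCCCCCOS(=O)(=O)c1ccc(C)cc1
F3 | step 4 | 5-[3,5-bis(benzyloxy)phenyl]pentylmagnesium bromide | Br[Mg]CCCCCc1cc(OCc2ccccc2)cc(OCc2ccccc2)c1
F4 | step 3 | 9-(5-bromopentyl)-9-borabicyclo[3.3.1]nonane | BrCCCCCB1C2CCCC1CCC2
F5 | step 1 | ethyl 2-acetylundec-10-enoate (racemic) | CCOC(=O)C(CCCCCCCC=C)C(C)=O
F6 | step 1 | 2-acetylundec-10-enoic acid (racemic) | OC(=O)C(CCCCCCCC=C)C(C)=O
F7 | step 1 | dodec-11-en-2-one | CC(=O)CCCCCCCCC=C
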